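## Structural features

Broussoflavonol B (19) is a flavone: a benzene ring A fused to a 4-pyranone ring C, with a 3,4-dihydroxyphenyl ring B on C2 and a methoxy group on C3. Ring A is hexasubstituted: C4a carries the C4 carbonyl, C5 and C7 carry hydroxyls, C8a carries the ring oxygen O1, and C6 and C8 each carry a 3-methylbut-2-enyl (prenyl) group. There is no stereocentre and no stereogenic double bond, so no stereocentres stand next to each other; every problem is one of regiochemistry and chemoselectivity. The fragile parts are the two trisubstituted prenyl alkenes, each ortho to a phenol (acid adds the phenol across them to give chromans, or adds solvent), and the electron-rich phloroglucinol and catechol rings (oxidation, C-alkylation with dearomatisation). The single O-methyl group on C3 has to be told apart from four free hydroxyls and is best carried from the start. The real difficulty is ring A, because direct prenylation of an acylphloroglucinol gives mixtures of O-, mono-, di- and geminally C-alkylated products. The key step uses the fact that the sequence C4a (acyl), C5 (O), C6 (C), C7 (O), C8 (C), C8a (O) is the pattern of a 3,5,7-trioxo ester that already bears the prenyl groups on C2 and C4 of the chain. Ring A, its three oxygens, both prenyl groups and the methoxyacetyl side chain then arise from one chain by closing the C4a–C8a bond, and because the resulting ketone is symmetric, either ortho hydroxyl can later become O1.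

## Logic of the disconnections

19 ⇒ 17. The O1–C2 bond of ring C is cut and the four phenolic O–H bonds are replaced by acetal O–C bonds. This leads to 17 (through 18, which need not be isolated), in which the free hydroxyl ortho to the ketone and the ring B carbonyl are placed for cyclodehydration. Ring closure and removal of all four acetals answer to the same reagent, so one operation gives the ring and the free target. The forward step must keep the acid weak and the time short, so that the phenols freed next to C6 and C8 do not add to the prenyl double bonds.

17 ⇒ 16. The C2–C3 bond is cut, between the methoxy-bearing carbon and the ring B carbonyl. Read forwards this is an acyl shift from oxygen to carbon within one molecule, so an intermolecular C-acylation of a crowded ketone is traded for an ester. The methoxy group stays on the future C3 throughout, so no late selective O-methylation is needed. The forward step needs clean enolisation of the methoxymethyl ketone with the ester carbonyl within reach.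

16 ⇒ 12 + 15. The ester C–O bond is cut. This is the convergent point, where ring B with its masked catechol is separated from the whole of ring A. The demand is that 12 has exactly one free hydroxyl and that it is ortho to the ketone. The acid 15 is coupled as such, because its acetals would not tolerate the hydrogen chloride that accompanies an acid chloride preparation.

12 ⇒ 11, and 15 ⇒ 14 ⇒ 13. Only acetal O–C bonds are cut. In 11 the two hydroxyls ortho to the ketone are equivalent, so it does not matter which stays free; the forward step must cap two hydroxyls and leave the hydrogen-bonded one. For ring B all three acidic positions of 13 are capped at once, and the ester-type acetal of 14 is then removed by base.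

11 ⇒ 10 ⇒ 9 (key disconnection). The C4a–C8a bond of ring A is cut, which unfolds the benzene ring into the chain of 10. Closing a lactone between C1 and the oxygen on C5 of that chain gives 9, a stable and isolable mask. This is the largest gain of the route: a hexasubstituted arene with three oxygens, two prenyl groups and the acyl side chain becomes a pyranone whose substituents are all placed by enolate chemistry. The forward step must open the lactone and then fold the chain in the Claisen sense (C6 onto C1), not in an aldol sense.

9 ⇒ 7 + 8. The bond between the exocyclic methylene and the side-chain carbonyl is cut. This removes the methoxyacetyl unit, which carries the future C3 and its methoxy group. The forward step needs carbon metalation of the ring methyl group beside an acidic hydroxyl, and an acyl donor that neither enolises nor releases a proton source. That is why 8 is preferred to the corresponding methyl ester.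

7 ⇒ 6. The lactone C–O bond is cut, back to the open 3,5-dioxo ester. The forward closure is an enol-oxygen acylation; it places both prenyl groups on sp2 carbons and removes the two stereocentres of 6.

6 ⇒ 4 + 5. The C4–C5 bond is cut, which removes the acetyl group. The forward step is the acylation of a keto ester dianion at its remote carbon, which already bears a prenyl group. It needs a dianion that forms only there and an acyl donor that adds once.

4 ⇒ 3 + 2, and 3 ⇒ 1 + 2. The two prenyl C–C bonds are cut in turn. Both are made at the keto ester stage, the remote one through the dianion and the one between the carbonyls through the monoanion. No 1,3-diketone has to be alkylated, which avoids the O-alkylation and double alkylation that would bring. What remains are 1 and 2, both bulk chemicals.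

## Other disconnections considered

Alternative 1: The cut is the C3–C4 bond of ring C.
- Forward key step: the ring A acid A1, 2-[1-[3,4-bis(methoxymethoxy)phenyl]-2-methoxyethenoxy]-4,6-bis(methoxymethoxy)-3,5-bis(3-methylbut-2-enyl)benzoic acid, would be turned into its acid chloride A2 in the flask. The electron-rich enol ether carbon (C3) would then attack the acyl chloride, close ring C and give the protected flavone A3 after loss of a proton.
- In its favour: the methoxy group and ring B arrive on one unit. The ring closes by a single irreversible C–C bond formation at the flavone oxidation level, with no separate acyl shift or dehydration. A3 has the same constitution as 18, so the end game would be shared.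
- Against it here: it leaves the main problem, the hexasubstituted ring A, untouched and asks for it as a salicylic acid. It requires an aryl 1-aryl-2-methoxyvinyl ether on a hindered phenol, for which no simple and reliable construction is at hand. The acyl chloride and the oxocarbenium ion formed on closure would sit beside four acetals and two nucleophilic prenyl alkenes.
- Comparison: on structure the two plans are equal in carrying the C3 methoxy group from an early stage. On mechanism the alternative is the better in needing no ester at a hindered phenol and no rearrangement, and the worse in functional group tolerance. On step economy it should be longer, because ring A with its carboxyl group, the enol ether and the ring closure are three separate tasks, whereas the chosen plan makes ring A together with its acyl group in one step.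

Alternative 2: The cut removes three bonds of ring A at once (C4a–C5, C5–C6 and C7–C8).
- Forward key step: the cyclobutenone A4, 2-(3-methylbut-2-enyl)-3-(triisopropylsilyloxy)cyclobut-2-en-1-one, would be heated in toluene with the siloxyalkyne A5, triisopropyl(5-methylhex-4-en-1-ynoxy)silane. Four-electron ring opening of A4 to a vinylketene, [2+2] addition to A5, a second ring opening and a six-electron closure would give the phenol A6 (Danheiser benzannulation).
- In its favour: five substituents are placed regiospecifically in one neutral thermal step. No phenoxide or enolate is involved, so neither O- versus C-alkylation nor a choice between Claisen and aldol folding arises. On regiochemical certainty of ring A it is the equal of the chosen plan, and on mildness of the ring-forming step it is the better.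
- Against it here: A6 still has an open carbon where C4a must carry the methoxyacetyl group. A Friedel–Crafts or Fries type acylation would have to follow at a position flanked by two oxygens, with a Lewis acid next to prenyl groups ortho to phenols. A4 and A5 each need several steps and are sensitive, and the silyl ethers add protecting group steps before ring C can be built.
- Comparison: structurally the alternative builds ring A without its acyl carbon, the chosen plan with it. Mechanistically a pericyclic cascade stands against an ionic cyclisation that needs selectivity between folding modes. In step economy the alternative should need clearly more steps to reach the stage of 11 (two reagent syntheses, benzannulation, acylation, desilylation) than the six of the chosen plan.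

Alternative 3: The cut is the C2–C3 bond, with the C4 carbonyl and C2 masked together as an isoxazole.
- Forward key step: the nitrile oxide A7, 3,4-bis(methoxymethoxy)benzonitrile oxide, made from the corresponding hydroximoyl chloride, would react with the sodium enolate of the fully protected ring A ketone A8, 2-methoxy-1-[2,4,6-tris(methoxymethoxy)-3,5-bis(3-methylbut-2-enyl)phenyl]ethanone. Addition, closure through oxygen and loss of water would give the isoxazole A9. Reductive N–O cleavage and hydrolysis would then uncover the 1,3-dicarbonyl unit, and acid would close ring C and remove the acetals as in step 12.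
- In its favour: the C2–C3 bond is made without an ester on the hindered ortho hydroxyl. All three ring A hydroxyls can carry the same protecting group, so no selective protection is needed. The isoxazole is a robust, non-enolisable mask. On these points it is the equal or the better of steps 7, 10 and 11.
- Against it here: A8 is the tris-acetal of 11, so the alternative does nothing for ring A and replaces only the later part. It adds oxime formation, chlorination, N–O cleavage and enaminone hydrolysis. The N–O cleavage cannot be a catalytic hydrogenation because of the prenyl alkenes (Mo(CO)6 or SmI2 would be needed). A slow addition of a crowded enolate would leave the nitrile oxide time to dimerise.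
- Comparison: structurally both plans reach the same dicarbonyl oxidation level with the methoxy group in place. Mechanistically an intermolecular cyclocondensation stands against an intramolecular acyl shift, which has the entropic advantage. In step economy the alternative should cost about three steps more.

Key step: step 6

Remarks on the chemistry:
- Compounds 9 and 11 are isomers (C19H26O5) and agree atom for atom with the bond formed in step 6; no structure needed correction. The bond closed there can equally be called C4a–C5, because the two ortho carbons of 11 are equivalent until ring C is closed.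
- Compounds 4, 6, 10 and 17 carry stereocentres alpha to carbonyl groups. They are used as racemates or as mixtures of diastereomers and enol forms, and every such centre becomes sp2 later.
- The amides 5 and 8 are taken as commercial reagents. If 8 had to be made, methyl methoxyacetate, N,O-dimethylhydroxylamine hydrochloride and iPrMgCl would give it in one step.
- Three points depart from the simplest plan. Both prenyl groups are placed on the keto ester before any 1,3-diketone exists. The side chain is introduced with an N-methoxy-N-methylamide instead of an enolisable ester. Two hydroxyls of 11 are capped before aroylation, so that only one ester can form.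

## Route

Step 1
Reactants: 1 methyl acetoacetate; 2 prenyl bromide (1-bromo-3-methylbut-2-ene)
Product: 3 methyl 7-methyl-3-oxooct-6-enoate
Conditions: NaH (1.1 equiv), THF, 0 °C; n-BuLi (1.05 equiv), 0 °C; 2 (1.0 equiv), 0 °C to rt; 1 M HCl
Reagents that add atoms: none
Why: Weiler dianion alkylation: the second deprotonation puts the more basic carbanion on the terminal carbon, which alone reacts with one equivalent of the allylic bromide, by SN2 at its primary carbon so that the prenyl group arrives unrearranged.

Step 2
Reactants: 3 methyl 7-methyl-3-oxooct-6-enoate; 2 prenyl bromide
Product: 4 methyl 7-methyl-2-(3-methylbut-2-enyl)-3-oxooct-6-enoate (racemic)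
Conditions: K2CO3 (1.5 equiv), 2 (0.95 equiv), acetone, reflux
Reagents that add atoms: none
Why: Monoanion C-alkylation of a β-keto ester with an allylic bromide under mild carbonate conditions; the bromide is kept slightly short so that double alkylation stays small, and the new stereocentre is racemic and is lost in step 4.

Step 3
Reactants: 4 methyl 7-methyl-2-(3-methylbut-2-enyl)-3-oxooct-6-enoate; 5 N-methoxy-N-methylacetamide
Product: 6 methyl 2,4-bis(3-methylbut-2-enyl)-3,5-dioxohexanoate (mixture of diastereomers and enol forms)
Conditions: LiN(iPr)2 (2.2 equiv), THF, −78 to 0 °C; 5 (1.2 equiv), −78 to 0 °C; 1 M HCl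
Reagents that add atoms: none
Why: Acylation of the α,γ-dianion of a β-keto ester at the γ carbon: after the first deprotonation between the carbonyls the second can only occur at C4, and the chelated tetrahedral adduct of the N-methoxy-N-methylamide survives until work-up, so the carbanion is neither acylated twice nor quenched by the more acidic product; the same sequence is standard for the 2,4-dimethyl analogues that lead to 3,5-dimethyl-4-hydroxypyranones.

Step 4
Reactants: 6 methyl 2,4-bis(3-methylbut-2-enyl)-3,5-dioxohexanoate
Product: 7 4-hydroxy-6-methyl-3,5-bis(3-methylbut-2-enyl)pyran-2-one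
Conditions: DBU (1.5 equiv), toluene, 90 °C; 1 M HCl wash
Reagents that add atoms: none
Why: Base-mediated lactonisation of a 3,5-dioxo ester: the enolate oxygen on C5 attacks the ester carbonyl (6-exo-trig), methoxide leaves and the ring tautomerises to the 4-hydroxypyran-2-one, which takes both former stereocentres to sp2 carbons.

Step 5
Reactants: 7 4-hydroxy-6-methyl-3,5-bis(3-methylbut-2-enyl)pyran-2-one; 8 N,2-dimethoxy-N-methylacetamide
Product: 9 4-hydroxy-6-(3-methoxy-2-oxopropyl)-3,5-bis(3-methylbut-2-enyl)pyran-2-one
Conditions: LiN(iPr)2 (2.2 equiv), THF, −78 to −20 °C; 8 (1.2 equiv), −78 to 0 °C; 1 M HCl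
Reagents that add atoms: none
Why: Harris-type acylation of a 4-hydroxy-6-methylpyranone dianion: the first equivalent of base removes the hydroxyl proton, the second the vinylogous methyl proton, and the carbanion adds once to the N-methoxy-N-methylamide; the prenyl methylenes are not activated by a carbonyl and should not be metalated.

Step 6
Reactants: 9 4-hydroxy-6-(3-methoxy-2-oxopropyl)-3,5-bis(3-methylbut-2-enyl)pyran-2-one
Product: 11 2-methoxy-1-[2,4,6-trihydroxy-3,5-bis(3-methylbut-2-enyl)phenyl]ethanone, via methyl 8-methoxy-2,4-bis(3-methylbut-2-enyl)-3,5,7-trioxooctanoate 10 (not isolated)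
Conditions: Mg(OMe)2 (5 equiv), MeOH, reflux, Ar; cold 1 M HCl to pH 3
Reagents that add atoms: magnesium methoxide, [Mg+2].[O-]C.[O-]C (one methoxide adds to C2 of 9 and becomes the ester group of 10; it is expelled again on ring closure, so 11 keeps none of its atoms)
Why: Magnesium-bound methoxide adds to the lactone carbonyl C2 of 9 and the ring opens to the polyenolate of 10, which the divalent magnesium holds as a chelate of the 3,5,7-trioxo array. The C6 methylene of 10 is the only unsubstituted carbon between two ketones, hence the most acidic and least hindered carbon nucleophile, and in the chelated U-shaped chain it lies within reach of the ester carbonyl C1. Its attack on C1 is a 6-exo-trig Claisen (Dieckmann-type) closure that forms the future C4a–C8a bond and closes ring A. Loss of methoxide gives a cyclohexane-1,3,5-trione that enolises to the aromatic triol, and this irreversible aromatisation draws all earlier equilibria, relactonisation to 9 included, forward. The closest known reaction type is the Mg(OMe)2 cyclisation of 3,5,7-trioxo esters and of 6-(2-oxoalkyl)-4-hydroxypyran-2-ones to acylphloroglucinols. No stereocentre is formed, and those at C2 and C4 of 10 disappear on aromatisation. The selectivity needed is Claisen over aldol folding: the aldol paths start either from the prenylated C2, which would create a quaternary carbon that cannot aromatise and so reverts, or from the methoxy-bearing C8, which is activated by one carbonyl only and is scarcely deprotonated by methoxide. Air is excluded and the work-up is cold and only mildly acidic, because 11 is an oxidisable phloroglucinol with prenyl groups ortho to phenols.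

Step 7
Reactants: 11 2-methoxy-1-[2,4,6-trihydroxy-3,5-bis(3-methylbut-2-enyl)phenyl]ethanone
Product: 12 1-[2-hydroxy-4,6-bis(methoxymethoxy)-3,5-bis(3-methylbut-2-enyl)phenyl]-2-methoxyethanone
Conditions: MOMCl (2.3 equiv), iPr2NEt (3 equiv), CH2Cl2, 0 °C to rt
Reagents that add atoms: chloromethyl methyl ether (MOMCl), COCCl
Why: Acetal formation with a hard electrophile and a weak amine base takes place at oxygen only; the hydroxyl para to the ketone and one of the two equivalent ortho hydroxyls are capped, after which the last hydroxyl is held in a strong hydrogen bond to the carbonyl and should not react with the limited amount of chloride.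

Step 8
Reactants: 13 3,4-dihydroxybenzoic acid
Product: 14 methoxymethyl 3,4-bis(methoxymethoxy)benzoate
Conditions: MOMCl (3.6 equiv), iPr2NEt (5 equiv), DMF, 0 °C to rt
Reagents that add atoms: chloromethyl methyl ether (MOMCl), COCCl
Why: The same O-alkylation on the carboxylate and both phenoxide oxygens caps all three acidic positions in one operation.

Step 9
Reactants: 14 methoxymethyl 3,4-bis(methoxymethoxy)benzoate
Product: 15 3,4-bis(methoxymethoxy)benzoic acid
Conditions: LiOH·H2O (3 equiv), THF/MeOH/H2O, rt; cold 1 M HCl to pH 4
Reagents that add atoms: lithium hydroxide, [Li+].[OH-] (supplies one oxygen of the carboxyl group)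
Why: Saponification: the methoxymethyl ester is an activated ester and is cleaved by hydroxide at room temperature, whereas aryl methoxymethyl ethers are inert to base; brief cold acidification to pH 4 spares the acetals.

Step 10
Reactants: 12 1-[2-hydroxy-4,6-bis(methoxymethoxy)-3,5-bis(3-methylbut-2-enyl)phenyl]-2-methoxyethanone; 15 3,4-bis(methoxymethoxy)benzoic acid
Product: 16 [2-(2-methoxyacetyl)-3,5-bis(methoxymethoxy)-4,6-bis(3-methylbut-2-enyl)phenyl] 3,4-bis(methoxymethoxy)benzoate
Conditions: EDC·HCl (1.5 equiv), DMAP (0.5 equiv), CH2Cl2, rt
Reagents that add atoms: none
Why: Steglich esterification: the carbodiimide activates the acid and 4-(dimethylamino)pyridine passes the acyl group to the phenol as an acylpyridinium ion, under neutral conditions that leave acetals and prenyl groups untouched; only one hydroxyl is free, so only one ester can form.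

Step 11
Reactants: 16 [2-(2-methoxyacetyl)-3,5-bis(methoxymethoxy)-4,6-bis(3-methylbut-2-enyl)phenyl] 3,4-bis(methoxymethoxy)benzoate
Product: 17 1-[3,4-bis(methoxymethoxy)phenyl]-3-[2-hydroxy-4,6-bis(methoxymethoxy)-3,5-bis(3-methylbut-2-enyl)phenyl]-2-methoxypropane-1,3-dione (racemic at C2, in equilibrium with enol forms)
Conditions: LiN(SiMe3)2 (3 equiv), THF, −78 °C to rt; AcOH
Reagents that add atoms: none
Why: Baker–Venkataraman rearrangement: the lithium enolate of the methoxymethyl ketone attacks the neighbouring aryl ester carbonyl through a six-membered cyclic transition state and the aryloxide leaves, so the aroyl group moves from oxygen to carbon; the stable chelated dianion of the product drives the shift, and the stereocentre at C2 is lost in step 12.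

Step 12
Reactants: 17 1-[3,4-bis(methoxymethoxy)phenyl]-3-[2-hydroxy-4,6-bis(methoxymethoxy)-3,5-bis(3-methylbut-2-enyl)phenyl]-2-methoxypropane-1,3-dione
Product: 19 broussoflavonol B, via 2-[3,4-bis(methoxymethoxy)phenyl]-3-methoxy-5,7-bis(methoxymethoxy)-6,8-bis(3-methylbut-2-enyl)chromen-4-one 18 (not isolated)
Conditions: HCl (ca. 1 M in MeOH, from conc. aq HCl), 40–45 °C, Ar, monitored
Reagents that add atoms: none
Why: Acid-catalysed cyclodehydration of a 2-hydroxyaryl 1,3-diketone (the phenol attacks the ring B carbonyl and the hemiketal loses water) should give the flavone, and the same methanolic acid transfers the four methoxymethyl groups to the solvent as dimethoxymethane; moderate temperature, exclusion of air and close monitoring are meant to stop the reaction before the freed phenols add to the prenyl double bonds.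

## Compound list

1 | methyl acetoacetate | COC(=O)CC(C)=O | starting material
2 | prenyl bromide (1-bromo-3-methylbut-2-ene) | CC(C)=CCBr | starting material
3 | methyl 7-methyl-3-oxooct-6-enoate | COC(=O)CC(=O)CCC=C(C)C | intermediate
4 | methyl 7-methyl-2-(3-methylbut-2-enyl)-3-oxooct-6-enoate (racemic) | COC(=O)C(CC=C(C)C)C(=O)CCC=C(C)C | intermediate
5 | N-methoxy-N-methylacetamide | CC(=O)N(C)OC | starting material
6 | methyl 2,4-bis(3-methylbut-2-enyl)-3,5-dioxohexanoate (mixture of diastereomers and enol forms) | COC(=O)C(CC=C(C)C)C(=O)C(CC=C(C)C)C(C)=O | intermediate
7 | 4-hydroxy-6-methyl-3,5-bis(3-methylbut-2-enyl)pyran-2-one | CC1=C(CC=C(C)C)C(O)=C(CC=C(C)C)C(=O)O1 | intermediate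
8 | N,2-dimethoxy-N-methylacetamide | COCC(=O)N(C)OC | starting material
9 | 4-hydroxy-6-(3-methoxy-2-oxopropyl)-3,5-bis(3-methylbut-2-enyl)pyran-2-one | COCC(=O)CC1=C(CC=C(C)C)C(O)=C(CC=C(C)C)C(=O)O1 | intermediate (precursor of the key step)
10 | methyl 8-methoxy-2,4-bis(3-methylbut-2-enyl)-3,5,7-trioxooctanoate (present as its magnesium enolate chelate; mixture of diastereomers) | COCC(=O)CC(=O)C(CC=C(C)C)C(=O)C(CC=C(C)C)C(=O)OC | intermediate (not isolated)
11 | 2-methoxy-1-[2,4,6-trihydroxy-3,5-bis(3-methylbut-2-enyl)phenyl]ethanone | COCC(=O)c1c(O)c(CC=C(C)C)c(O)c(CC=C(C)C)c1O | intermediate (product of the key step)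
12 | 1-[2-hydroxy-4,6-bis(methoxymethoxy)-3,5-bis(3-methylbut-2-enyl)phenyl]-2-methoxyethanone | COCC(=O)c1c(O)c(CC=C(C)C)c(OCOC)c(CC=C(C)C)c1OCOC | intermediate
13 | 3,4-dihydroxybenzoic acid | O=C(O)c1ccc(O)c(O)c1 | starting material
14 | methoxymethyl 3,4-bis(methoxymethoxy)benzoate | COCOC(=O)c1ccc(OCOC)c(OCOC)c1 | intermediate
15 | 3,4-bis(methoxymethoxy)benzoic acid | COCOc1ccc(C(=O)O)cc1OCOC | intermediate
16 | [2-(2-methoxyacetyl)-3,5-bis(methoxymethoxy)-4,6-bis(3-methylbut-2-enyl)phenyl] 3,4-bis(methoxymethoxy)benzoate | COCC(=O)c1c(OC(=O)c2ccc(OCOC)c(OCOC)c2)c(CC=C(C)C)c(OCOC)c(CC=C(C)C)c1OCOC | intermediate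
17 | 1-[3,4-bis(methoxymethoxy)phenyl]-3-[2-hydroxy-4,6-bis(methoxymethoxy)-3,5-bis(3-methylbut-2-enyl)phenyl]-2-methoxypropane-1,3-dione (racemic, enolisable) | COCOc1ccc(C(=O)C(OC)C(=O)c2c(O)c(CC=C(C)C)c(OCOC)c(CC=C(C)C)c2OCOC)cc1OCOC | intermediate
18 | 2-[3,4-bis(methoxymethoxy)phenyl]-3-methoxy-5,7-bis(methoxymethoxy)-6,8-bis(3-methylbut-2-enyl)chromen-4-one | COc1c(-c2ccc(OCOC)c(OCOC)c2)oc2c(CC=C(C)C)c(OCOC)c(CC=C(C)C)c(OCOC)c2c1=O | intermediate (not isolated)
19 | broussoflavonol B, 2-(3,4-dihydroxyphenyl)-5,7-dihydroxy-3-methoxy-6,8-bis(3-methylbut-2-enyl)chromen-4-one (achiral) | COc1c(-c2ccc(O)c(O)c2)oc2c(CC=C(C)C)c(O)c(CC=C(C)C)c(O)c2c1=O | target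

## Step count and least certain steps

Total step count: 12. Longest linear sequence: 10 (steps 1 to 7 and 10 to 12); steps 8 and 9 form the side branch to 15.

Step 6 (key step).
- What may go wrong: methanolysis of the lactone may be slow or fail, because 9 sits as its unreactive 4-oxido magnesium salt and C2 is shielded by the prenyl group on C3. Prolonged heating could then allow retro-Claisen loss of the methoxyacetyl group, or aldol-type closure through the methoxy-bearing methylene.
- Fallback: it sets out from 6 and returns at 11. Compound 6 would be converted into its trianion with LiN(iPr)2 (3.3 equiv) in THF and acylated at the terminal methyl group with 8. This would give 10 directly as an isolated open-chain triketo ester, with no lactone to open. Compound 10 would then be folded to 11 with Mg(OMe)2 in methanol at room temperature. No new compound is needed.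

Step 3.
- What may go wrong: proton transfer from the acetyl group of 5 to the hindered secondary carbanion (enolisation of the acyl donor) may outrun addition and return 4.
- Fallback: it sets out from 4 and returns at 6. The same dianion would be added to acetaldehyde at −78 °C, an aldol addition that is fast even for crowded dianions, to give methyl 5-hydroxy-2,4-bis(3-methylbut-2-enyl)-3-oxohexanoate F1. Oxidation of the secondary alcohol with Dess–Martin periodinane in CH2Cl2 would give 6.

Step 5.
- What may go wrong: carbon metalation may be incomplete, because the lithium 4-oxide is poorly soluble and the methyl group lies next to the prenyl group on C5. The crowded carbanion may also add sluggishly, so that 7 is recovered.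
- Fallback: it sets out from 7 and returns at 9. The dianion would be added to methoxyacetaldehyde, a smaller and more reactive electrophile, to give 4-hydroxy-6-(2-hydroxy-3-methoxypropyl)-3,5-bis(3-methylbut-2-enyl)pyran-2-one F2. Oxidation with Dess–Martin periodinane would give 9.

Step 10.
- What may go wrong: acyl transfer to a phenol that is hydrogen-bonded to the ketone and flanked by a prenyl group may be slow, so that rearrangement of the activated acid to the N-acylurea outruns esterification.
- Fallback: it sets out from 12 and 15 and returns at 17, passing over 16. Compound 15 would be converted under neutral conditions with 1-chloro-N,N,2-trimethylprop-1-en-1-amine into 3,4-bis(methoxymethoxy)benzoyl chloride F3. The lithium phenoxide enolate of 12 (LiN(SiMe3)2, 3.2 equiv, THF, −78 °C) would then be aroylated directly on carbon. Any ester formed on oxygen would rearrange under the excess base, so 17 should result in one flask.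

Step 12.
- What may go wrong: acid-catalysed addition of the 7- or 5-hydroxyl to the neighbouring prenyl double bond (chroman formation), or of methanol to the alkenes, during the time that cleavage of four acetals needs.
- Fallback: it sets out from 11 and 13 and returns at 19. It replaces every acetal by an allyl ether, so that strong acid is never needed and no phenol is free while acid is present.
  - Compound 11 with allyl bromide and K2CO3 in acetone would give 1-[2-hydroxy-3,5-bis(3-methylbut-2-enyl)-4,6-bis(prop-2-enoxy)phenyl]-2-methoxyethanone F4.
  - Compound 13 with allyl bromide and K2CO3 in DMF would give prop-2-enyl 3,4-bis(prop-2-enoxy)benzoate F5, and NaOH in aqueous methanol would give 3,4-bis(prop-2-enoxy)benzoic acid F6.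
  - Carbodiimide coupling of F4 with F6 would give [2-(2-methoxyacetyl)-4,6-bis(3-methylbut-2-enyl)-3,5-bis(prop-2-enoxy)phenyl] 3,4-bis(prop-2-enoxy)benzoate F7.
  - LiN(SiMe3)2 would rearrange F7 to 1-[3,4-bis(prop-2-enoxy)phenyl]-3-[2-hydroxy-3,5-bis(3-methylbut-2-enyl)-4,6-bis(prop-2-enoxy)phenyl]-2-methoxypropane-1,3-dione F8.
  - Catalytic p-toluenesulfonic acid in toluene at 60 °C would close ring C to 3-methoxy-6,8-bis(3-methylbut-2-enyl)-5,7-bis(prop-2-enoxy)-2-[3,4-bis(prop-2-enoxy)phenyl]chromen-4-one F9.
  - Pd(PPh3)4 (zerovalent palladium) with morpholine in THF would remove the four allyl groups without touching the prenyl groups and give 19.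

## Further compounds

F0 | step 6 | none | none
F1 | step 3 | methyl 5-hydroxy-2,4-bis(3-methylbut-2-enyl)-3-oxohexanoate (mixture of diastereomers) | COC(=O)C(CC=C(C)C)C(=O)C(CC=C(C)C)C(C)O
F2 | step 5 | 4-hydroxy-6-(2-hydroxy-3-methoxypropyl)-3,5-bis(3-methylbut-2-enyl)pyran-2-one (racemic) | COCC(O)CC1=C(CC=C(C)C)C(O)=C(CC=C(C)C)C(=O)O1
F3 | step 10 | 3,4-bis(methoxymethoxy)benzoyl chloride | COCOc1ccc(C(Cl)=O)cc1OCOC
F4 | step 12 | 1-[2-hydroxy-3,5-bis(3-methylbut-2-enyl)-4,6-bis(prop-2-enoxy)phenyl]-2-methoxyethanone | COCC(=O)c1c(O)c(CC=C(C)C)c(OCC=C)c(CC=C(C)C)c1OCC=C
F5 | step 12 | prop-2-enyl 3,4-bis(prop-2-enoxy)benzoate | C=CCOC(=O)c1ccc(OCC=C)c(OCC=C)c1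
F6 | step 12 | 3,4-bis(prop-2-enoxy)benzoic acid | C=CCOc1ccc(C(=O)O)cc1OCC=C
F7 | step 12 | [2-(2-methoxyacetyl)-4,6-bis(3-methylbut-2-enyl)-3,5-bis(prop-2-enoxy)phenyl] 3,4-bis(prop-2-enoxy)benzoate | COCC(=O)c1c(OC(=O)c2ccc(OCC=C)c(OCC=C)c2)c(CC=C(C)C)c(OCC=C)c(CC=C(C)C)c1OCC=C
F8 | step 12 | 1-[3,4-bis(prop-2-enoxy)phenyl]-3-[2-hydroxy-3,5-bis(3-methylbut-2-enyl)-4,6-bis(prop-2-enoxy)phenyl]-2-methoxypropane-1,3-dione (racemic, enolisable) | C=CCOc1ccc(C(=O)C(OC)C(=O)c2c(O)c(CC=C(C)C)c(OCC=C)c(CC=C(C)C)c2OCC=C)cc1OCC=C
F9 | step 12 | 3-methoxy-6,8-bis(3-methylbut-2-enyl)-5,7-bis(prop-2-enoxy)-2-[3,4-bis(prop-2-enoxy)phenyl]chromen-4-one | COc1c(-c2ccc(OCC=C)c(OCC=C)c2)oc2c(CC=C(C)C)c(OCC=C)c(CC=C(C)C)c(OCC=C)c2c1=O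
A1 | alternative 1 | 2-[1-[3,4-bis(methoxymethoxy)phenyl]-2-methoxyethenoxy]-4,6-bis(methoxymethoxy)-3,5-bis(3-methylbut-2-enyl)benzoic acid (enol ether geometry not defined) | COC=C(Oc1c(CC=C(C)C)c(OCOC)c(CC=C(C)C)c(OCOC)c1C(=O)O)c1ccc(OCOC)c(OCOC)c1
A2 | alternative 1 | 2-[1-[3,4-bis(methoxymethoxy)phenyl]-2-methoxyethenoxy]-4,6-bis(methoxymethoxy)-3,5-bis(3-methylbut-2-enyl)benzoyl chloride | COC=C(Oc1c(CC=C(C)C)c(OCOC)c(CC=C(C)C)c(OCOC)c1C(Cl)=O)c1ccc(OCOC)c(OCOC)c1
A3 | alternative 1 | 2-[3,4-bis(methoxymethoxy)phenyl]-3-methoxy-5,7-bis(methoxymethoxy)-6,8-bis(3-methylbut-2-enyl)chromen-4-one (same constitution as 18) | COc1c(-c2ccc(OCOC)c(OCOC)c2)oc2c(CC=C(C)C)c(OCOC)c(CC=C(C)C)c(OCOC)c2c1=O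
A4 | alternative 2 | 2-(3-methylbut-2-enyl)-3-(triisopropylsilyloxy)cyclobut-2-en-1-one | O=C1CC(O[Si](C(C)C)(C(C)C)C(C)C)=C1CC=C(C)C
A5 | alternative 2 | triisopropyl(5-methylhex-4-en-1-ynoxy)silane | CC(C)=CCC#CO[Si](C(C)C)(C(C)C)C(C)C
A6 | alternative 2 | 2,4-bis(3-methylbut-2-enyl)-3,5-bis(triisopropylsilyloxy)phenol | Oc1cc(O[Si](C(C)C)(C(C)C)C(C)C)c(CC=C(C)C)c(O[Si](C(C)C)(C(C)C)C(C)C)c1CC=C(C)C
A7 | alternative 3 | 3,4-bis(methoxymethoxy)benzonitrile oxide | COCOc1ccc(C#[N+][O-])cc1OCOC
A8 | alternative 3 | 2-methoxy-1-[2,4,6-tris(methoxymethoxy)-3,5-bis(3-methylbut-2-enyl)phenyl]ethanone | COCC(=O)c1c(OCOC)c(CC=C(C)C)c(OCOC)c(CC=C(C)C)c1OCOC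
A9 | alternative 3 | 3-[3,4-bis(methoxymethoxy)phenyl]-4-methoxy-5-[2,4,6-tris(methoxymethoxy)-3,5-bis(3-methylbut-2-enyl)phenyl]isoxazole | COCOc1ccc(-c2noc(-c3c(OCOC)c(CC=C(C)C)c(OCOC)c(CC=C(C)C)c3OCOC)c2OC)cc1OCOC
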